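**Retrosynthetic overview**

1. Numbering (octahydroindene): C1 (CH–OAc), C2 (C=O), C3, C3a/C7a (ring fusion), C4 (C=CH2), C5 (CH–O-angeloyl), C6 (CH–OH), C7 (CH–iPr); ring A is the six-membered ring, ring B the five-membered ring. Late disconnections: C1 acetate and C5 angelate (acylations), C5–O (SeO2 allylic hydroxylation), C4=CH2 (Wittig on a C4 ketone), C3a–H (cis to trans epimerization).
2. Key disconnection: the hydrindan-4-one is unravelled to a monocyclic 1-vinylcyclopentyl silyl ether with an α-silyloxy acetaldehyde arm on the neighbouring carbon. A Prins cyclization (bond C2–C3) followed by a pinacol shift (bond C3a–C7a) closes ring B and inserts the internal vinyl carbon (C3a) into the cyclopentane C4–C5–C6–C7–C7a, which thereby grows into ring A.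
3. Enabling feature: in ring A the methylene-bearing carbon C4 (a masked ketone) sits next to ring-fusion carbon C3a, and in ring B the carbonyl carbon C2 is β to both fusion atoms with C1 oxygenated. This 4-oxo-2-oxy-hydrindane pattern is what a ring-enlarging cyclopentane annulation delivers; C6, C7 and C7a ride through on the old cyclopentane.
4. The cyclopentane comes from (R)-4-silyloxycyclopentenone: β-isopropylation with re-oxidation to the enone, conjugate reduction (H anti to OSi, so iPr cis to OSi), syn-aldol trapping anti to iPr, then vinyl addition.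
5. Ring order: cyclopentane (chiral pool), then a transient six-membered Prins ring, then ring B and ring A together in step 8.

Key step: step 8

Remark: TBS = tert-butyldimethylsilyl, TES = triethylsilyl, PMB = 4-methoxybenzyl; the carbinol centres created in step 4 (tertiary) and step 8 (C2–OH) are erased in steps 8 and 11, so either epimer serves and the SMILES show the one expected.

**Route**

Step 1
Reactants: 1 (R)-4-(TBS-oxy)cyclopent-2-en-1-one; 2 isopropylmagnesium chloride
Product: 4 (R)-4-(TBS-oxy)-3-isopropylcyclopent-2-en-1-one, via magnesium enolate 3 (not isolated)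
Conditions: iPrMgCl, CuBr·SMe2 (cat.), THF, −78 °C; then PhS(Cl)=NtBu, −78 °C → rt
Reagents that add atoms: isopropylmagnesium chloride, CC(C)[Mg]Cl
Why: Copper-catalysed 1,4-addition anti to the silyloxy group followed by one-pot enolate dehydrogenation with N-tert-butylbenzenesulfinimidoyl chloride (S-attack, then syn-elimination) should return the enone with isopropyl on the β-carbon; the C4 stereocentre is untouched.

Step 2
Reactants: 4 (R)-4-(TBS-oxy)-3-isopropylcyclopent-2-en-1-one; 5 dimethylphenylsilane; 6 2-(PMB-oxy)acetaldehyde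
Product: 8 (2R,3S,4R)-4-(TBS-oxy)-2-[(1R)-1-hydroxy-2-(PMB-oxy)ethyl]-3-isopropylcyclopentan-1-one, via silyl enol ether 7 (not isolated)
Conditions: [(Ph3P)CuH]6 (cat.), PhMe2SiH, toluene, rt; then 6, TiCl4, CH2Cl2, −78 °C
Reagents that add atoms: 2-[(4-methoxybenzyl)oxy]acetaldehyde, O=CCOCc1ccc(OC)cc1
Why: Copper hydride 1,4-reduction delivers hydride to C3 anti to the C4 silyloxy group (isopropyl ends cis to it) and gives the regiodefined enol silane, and the chelation-controlled Mukaiyama aldol addition to the TiCl4-bound α-alkoxy aldehyde should then occur anti to the isopropyl group (C2 trans to C3) with syn simple diastereoselection at the carbinol carbon.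

Step 3
Reactants: 8 aldol adduct; 9 tert-butyldimethylsilyl trifluoromethanesulfonate
Product: 10 (2R,3S,4R)-4-(TBS-oxy)-2-[(1R)-1-(TBS-oxy)-2-(PMB-oxy)ethyl]-3-isopropylcyclopentan-1-one
Conditions: TBSOTf, 2,6-lutidine, CH2Cl2, −78 °C
Reagents that add atoms: tert-butyldimethylsilyl trifluoromethanesulfonate, CC(C)(C)[Si](C)(C)OS(=O)(=O)C(F)(F)F
Why: O-Silylation of the secondary aldol hydroxyl with a silyl triflate at low temperature is faster than enol silane formation or retro-aldol cleavage and touches no stereocentre.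

Step 4
Reactants: 10 bis-silyl ketone; 11 vinylmagnesium bromide
Product: 12 (1S,2R,3S,4R)-1-ethenyl-4-(TBS-oxy)-2-[(1R)-1-(TBS-oxy)-2-(PMB-oxy)ethyl]-3-isopropylcyclopentan-1-ol
Conditions: vinylMgBr, CeCl3, THF, −78 °C
Reagents that add atoms: vinylmagnesium bromide, C=C[Mg]Br
Why: The weakly basic organocerium reagent should undergo 1,2-addition to the hindered, enolisable ketone without β-elimination of the silyloxy group, mainly anti to the adjacent C2 branch; the new carbinol configuration is not needed later.

Step 5
Reactants: 12 tertiary allylic alcohol; 13 triethylsilyl trifluoromethanesulfonate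
Product: 14 triethylsilyl ether of 12
Conditions: TESOTf, 2,6-lutidine, CH2Cl2, −78 → 0 °C
Reagents that add atoms: triethylsilyl trifluoromethanesulfonate, CC[Si](CC)(CC)OS(=O)(=O)C(F)(F)F
Why: O-Silylation of the tertiary allylic alcohol installs the electron-releasing group that later drives the pinacol shift and prevents lactol formation with the aldehyde.

Step 6
Reactants: 14 PMB ether
Product: 15 primary alcohol (14 with the PMB group removed; other centres unchanged)
Conditions: DDQ, CH2Cl2/pH 7 buffer, 0 °C
Reagents that add atoms: none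
Why: Oxidative cleavage of the 4-methoxybenzyl ether by DDQ (benzylic hydride abstraction, then hydrolysis) is orthogonal to the three silyl ethers and the vinyl group.

Step 7
Reactants: 15 primary alcohol
Product: 16 α-silyloxy aldehyde (CH2OH of 15 oxidised to CHO; (R) at the silyloxy carbon)
Conditions: Dess–Martin periodinane, NaHCO3, CH2Cl2, 0 °C → rt
Reagents that add atoms: none
Why: Dess–Martin oxidation under buffered conditions should give the aldehyde without epimerising the α-silyloxy centre or cleaving the silyl ethers.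

Step 8
Reactants: 16 α-silyloxy aldehyde
Product: 18 (1R,2R,3aS,6R,7S,7aS)-1,6-bis(TBS-oxy)-2-hydroxy-7-isopropyl-octahydro-4H-inden-4-one (cis-fused), via Prins cation 17 (not isolated)
Conditions: SnCl4, CH2Cl2, −78 → −20 °C; then 1 M HCl, THF, 0 °C
Reagents that add atoms: none
Why: SnCl4 activates the aldehyde, the terminal vinyl carbon adds to it (Prins addition through a chair with the side-chain silyloxy group equatorial), and the positive charge building at the internal vinyl carbon, next to the triethylsilyloxy carbinol carbon, is discharged by a pinacol 1,2-shift of the cyclopentane bond C1–C2, after which loss of the silyl group leaves the ketone. The closest known reaction type is the Prins–pinacol ring-enlarging cyclopentane annulation of 1-alkenyl-2-(2,2-dialkoxyethyl)cycloalkyl silyl ethers; here the electrophile is a Lewis-acid-bound aldehyde in place of an ionised acetal. Ring closures: the transient six-membered carbocycle forms by 6-endo-trig cation–olefin cyclization, and the shift contracts it to ring B (C1–C2–C3–C3a–C7a) while the old cyclopentane is expanded by one carbon (the internal vinyl carbon, now C3a) to the cyclohexanone ring A. Stereocontrol: the migrating carbon (C7a) moves with retention and C1, C6 and C7 are spectators, while the new fusion centre C3a is formed cis to C7a from either carbinol epimer because the two-atom tether lets the migrating carbon reach only one face of the cationic carbon; the new C2 carbinol (oxygen equatorial in the chair) is removed later. Selectivity needed: shift of the ring-fusion bond C1–C2 over the C1–C5 bond (bridged ketone), chloride capture and ionisation of the tertiary allylic silyl ether. This should be secured by the participation of the more substituted bond as in the known annulations, by the absence of an allylic hydrogen (no ene path) and by the silyloxy oxygen, which makes the shift a fast intramolecular termination at low temperature.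

Step 9
Reactants: 18 cis-fused ketone
Product: 19 (1R,2R,3aR,6R,7S,7aS)-1,6-bis(TBS-oxy)-2-hydroxy-7-isopropyl-octahydro-4H-inden-4-one (trans-fused)
Conditions: DBU, toluene, 40 °C (to equilibrium; recovered cis isomer resubmitted)
Reagents that add atoms: none
Why: Base-mediated enolisation toward C3a equilibrates the ring fusion (thermodynamic epimerisation); the trans-fused hydrindan-4-one with the C7 isopropyl equatorial should be the more stable isomer, and silyloxide is a poor leaving group for the competing E1cB path.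

Step 10
Reactants: 19 trans-fused ketone; 20 methyltriphenylphosphonium bromide
Product: 21 (1R,2R,3aR,6R,7S,7aR)-1,6-bis(TBS-oxy)-7-isopropyl-4-methylidene-octahydro-1H-inden-2-ol
Conditions: Ph3PCH3Br, KOtBu, THF, 0 °C → rt
Reagents that add atoms: methyltriphenylphosphonium bromide, C[P+](c1ccccc1)(c1ccccc1)c1ccccc1.[Br-]
Why: Wittig methylenation of the cyclohexanone; the free C2 hydroxyl is only deprotonated by excess ylide and C3a stays in its thermodynamic trans configuration under the basic conditions.

Step 11
Reactants: 21 methylidene alcohol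
Product: 22 (1R,3aR,6R,7S,7aR)-1,6-bis(TBS-oxy)-7-isopropyl-4-methylidene-octahydro-2H-inden-2-one
Conditions: Dess–Martin periodinane, NaHCO3, CH2Cl2, 0 °C → rt
Reagents that add atoms: none
Why: Dess–Martin oxidation of the only free hydroxyl should give the cyclopentanone without epimerising the α-silyloxy centre C1 or moving the exocyclic double bond.

Step 12
Reactants: 22 methylidene ketone; 23 tert-butyl hydroperoxide
Product: 24 (1R,3aR,5S,6S,7S,7aR)-1,6-bis(TBS-oxy)-5-hydroxy-7-isopropyl-4-methylidene-octahydro-2H-inden-2-one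
Conditions: SeO2 (cat.), t-BuOOH, CH2Cl2, 0 °C → rt
Reagents that add atoms: tert-butyl hydroperoxide, CC(C)(C)OO
Why: Selenium dioxide allylic hydroxylation (ene reaction, then 2,3-sigmatropic shift) of the 1,1-disubstituted alkene should attack the allylic CH2 (C5) in preference to the ring-fusion CH, removing the axial hydrogen and returning oxygen to the same face, which is also anti to the axial C6 silyloxy group, so the C5 hydroxyl is axial and trans to the C6 oxygen.

Step 13
Reactants: 24 allylic alcohol; 25 angelic acid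
Product: 26 (1R,3aR,5S,6S,7S,7aR)-1,6-bis(TBS-oxy)-7-isopropyl-4-methylidene-2-oxo-octahydro-1H-inden-5-yl (Z)-2-methylbut-2-enoate
Conditions: angelic acid, 2,4,6-trichlorobenzoyl chloride, Et3N, toluene, rt; then 24, toluene, 75 °C
Reagents that add atoms: angelic acid, C/C=C(/C)C(=O)O
Why: Acylation through the mixed 2,4,6-trichlorobenzoic anhydride (Yamaguchi-type esterification without nucleophilic catalyst) should transfer the angeloyl group without Z to E isomerisation, with retention at the carbinol carbon.

Step 14
Reactants: 26 bis-silyl angelate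
Product: 27 (1R,3aR,5S,6S,7S,7aR)-1,6-dihydroxy-7-isopropyl-4-methylidene-2-oxo-octahydro-1H-inden-5-yl (Z)-2-methylbut-2-enoate
Conditions: HF·pyridine, pyridine, THF, 0 °C → rt
Reagents that add atoms: none
Why: Fluoride-mediated desilylation should remove both silyl ethers while leaving the ester, the α-ketol and the allylic system intact; the trans-diaxial C5/C6 oxygens cannot exchange the angeloyl group.

Step 15
Reactants: 27 diol; 28 acetic anhydride
Product: 29 (1R,3aR,5S,6S,7S,7aR)-1-acetoxy-6-hydroxy-7-isopropyl-4-methylidene-2-oxo-octahydro-1H-inden-5-yl (Z)-2-methylbut-2-enoate (target)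
Conditions: Ac2O (1.1 equiv), pyridine, CH2Cl2, 0 °C
Reagents that add atoms: acetic anhydride, CC(=O)OC(C)=O
Why: Selective O-acetylation of the less hindered α-ketol hydroxyl at C1; the C6 hydroxyl is axial and flanked by the isopropyl-bearing and angeloyloxy-bearing carbons and should react much more slowly.

**Compound list**

1 | (R)-4-(TBS-oxy)cyclopent-2-en-1-one | O=C1C=C[C@H](O[Si](C)(C)C(C)(C)C)C1 | starting material
2 | isopropylmagnesium chloride | CC(C)[Mg]Cl | starting material
3 | chloromagnesium enolate of (4R)-trans-4-(TBS-oxy)-3-isopropylcyclopentanone (formed in the flask) | Cl[Mg]OC1=C[C@@H](C(C)C)[C@H](O[Si](C)(C)C(C)(C)C)C1 | intermediate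
4 | (R)-4-(TBS-oxy)-3-isopropylcyclopent-2-en-1-one | O=C1C=C(C(C)C)[C@H](O[Si](C)(C)C(C)(C)C)C1 | intermediate
5 | dimethylphenylsilane | C[SiH](C)c1ccccc1 | starting material
6 | 2-[(4-methoxybenzyl)oxy]acetaldehyde | O=CCOCc1ccc(OC)cc1 | starting material
7 | dimethylphenylsilyl enol ether of (4R)-cis-4-(TBS-oxy)-3-isopropylcyclopentanone (formed in the flask) | C[Si](C)(OC1=C[C@H](C(C)C)[C@H](O[Si](C)(C)C(C)(C)C)C1)c1ccccc1 | intermediate
8 | (2R,3S,4R)-4-(TBS-oxy)-2-[(1R)-1-hydroxy-2-(PMB-oxy)ethyl]-3-isopropylcyclopentan-1-one (side chain trans to iPr; iPr cis to OTBS; syn aldol) | O=C1[C@@H]([C@@H](O)COCc2ccc(OC)cc2)[C@H](C(C)C)[C@H](O[Si](C)(C)C(C)(C)C)C1 | intermediate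
9 | tert-butyldimethylsilyl trifluoromethanesulfonate | CC(C)(C)[Si](C)(C)OS(=O)(=O)C(F)(F)F | starting material
10 | TBS ether of 8 at the side-chain carbinol | O=C1[C@@H]([C@@H](O[Si](C)(C)C(C)(C)C)COCc2ccc(OC)cc2)[C@H](C(C)C)[C@H](O[Si](C)(C)C(C)(C)C)C1 | intermediate
11 | vinylmagnesium bromide | C=C[Mg]Br | starting material
12 | (1S,2R,3S,4R)-1-ethenyl-4-(TBS-oxy)-2-[(1R)-1-(TBS-oxy)-2-(PMB-oxy)ethyl]-3-isopropylcyclopentan-1-ol (vinyl trans to side chain) | C=C[C@]1(O)[C@@H]([C@@H](O[Si](C)(C)C(C)(C)C)COCc2ccc(OC)cc2)[C@H](C(C)C)[C@H](O[Si](C)(C)C(C)(C)C)C1 | intermediate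
13 | triethylsilyl trifluoromethanesulfonate | CC[Si](CC)(CC)OS(=O)(=O)C(F)(F)F | starting material
14 | triethylsilyl ether of 12 | C=C[C@]1(O[Si](CC)(CC)CC)[C@@H]([C@@H](O[Si](C)(C)C(C)(C)C)COCc2ccc(OC)cc2)[C@H](C(C)C)[C@H](O[Si](C)(C)C(C)(C)C)C1 | intermediate
15 | primary alcohol from 14 (PMB removed) | C=C[C@]1(O[Si](CC)(CC)CC)[C@@H]([C@@H](O[Si](C)(C)C(C)(C)C)CO)[C@H](C(C)C)[C@H](O[Si](C)(C)C(C)(C)C)C1 | intermediate
16 | α-silyloxy aldehyde from 15 | C=C[C@]1(O[Si](CC)(CC)CC)[C@@H]([C@@H](O[Si](C)(C)C(C)(C)C)C=O)[C@H](C(C)C)[C@H](O[Si](C)(C)C(C)(C)C)C1 | intermediate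
17 | Prins cation: bicyclo[4.3.0]nonyl cation with the charge next to the triethylsilyloxy carbon; new oxygen bound to tin (formed in the flask) | [CH+]1C[C@@H](O[Sn-](Cl)(Cl)(Cl)Cl)[C@H](O[Si](C)(C)C(C)(C)C)[C@H]2[C@H](C(C)C)[C@H](O[Si](C)(C)C(C)(C)C)C[C@]12O[Si](CC)(CC)CC | intermediate
18 | (1R,2R,3aS,6R,7S,7aS)-1,6-bis(TBS-oxy)-2-hydroxy-7-isopropyl-octahydro-4H-inden-4-one (cis-fused) | O=C1[C@H]2C[C@@H](O)[C@H](O[Si](C)(C)C(C)(C)C)[C@H]2[C@H](C(C)C)[C@H](O[Si](C)(C)C(C)(C)C)C1 | intermediate
19 | (1R,2R,3aR,6R,7S,7aS)-1,6-bis(TBS-oxy)-2-hydroxy-7-isopropyl-octahydro-4H-inden-4-one (trans-fused) | O=C1[C@@H]2C[C@@H](O)[C@H](O[Si](C)(C)C(C)(C)C)[C@H]2[C@H](C(C)C)[C@H](O[Si](C)(C)C(C)(C)C)C1 | intermediate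
20 | methyltriphenylphosphonium bromide | C[P+](c1ccccc1)(c1ccccc1)c1ccccc1.[Br-] | starting material
21 | (1R,2R,3aR,6R,7S,7aR)-1,6-bis(TBS-oxy)-7-isopropyl-4-methylidene-octahydro-1H-inden-2-ol | C=C1[C@@H]2C[C@@H](O)[C@H](O[Si](C)(C)C(C)(C)C)[C@H]2[C@H](C(C)C)[C@H](O[Si](C)(C)C(C)(C)C)C1 | intermediate
22 | (1R,3aR,6R,7S,7aR)-1,6-bis(TBS-oxy)-7-isopropyl-4-methylidene-octahydro-2H-inden-2-one | C=C1[C@@H]2CC(=O)[C@H](O[Si](C)(C)C(C)(C)C)[C@H]2[C@H](C(C)C)[C@H](O[Si](C)(C)C(C)(C)C)C1 | intermediate
23 | tert-butyl hydroperoxide | CC(C)(C)OO | starting material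
24 | (1R,3aR,5S,6S,7S,7aR)-1,6-bis(TBS-oxy)-5-hydroxy-7-isopropyl-4-methylidene-octahydro-2H-inden-2-one | C=C1[C@@H]2CC(=O)[C@H](O[Si](C)(C)C(C)(C)C)[C@H]2[C@H](C(C)C)[C@H](O[Si](C)(C)C(C)(C)C)[C@H]1O | intermediate
25 | angelic acid, (Z)-2-methylbut-2-enoic acid | C/C=C(/C)C(=O)O | starting material
26 | C5 angelate of 24 | C=C1[C@@H]2CC(=O)[C@H](O[Si](C)(C)C(C)(C)C)[C@H]2[C@H](C(C)C)[C@H](O[Si](C)(C)C(C)(C)C)[C@H]1OC(=O)/C(C)=C\C | intermediate
27 | (1R,3aR,5S,6S,7S,7aR)-1,6-dihydroxy-7-isopropyl-4-methylidene-2-oxo-octahydro-1H-inden-5-yl (Z)-2-methylbut-2-enoate | C=C1[C@@H]2CC(=O)[C@H](O)[C@H]2[C@H](C(C)C)[C@H](O)[C@H]1OC(=O)/C(C)=C\C | intermediate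
28 | acetic anhydride | CC(=O)OC(C)=O | starting material
29 | (1R,3aR,5S,6S,7S,7aR)-1-acetoxy-6-hydroxy-7-isopropyl-4-methylidene-2-oxo-octahydro-1H-inden-5-yl (Z)-2-methylbut-2-enoate | C=C1[C@@H]2CC(=O)[C@H](OC(C)=O)[C@H]2[C@H](C(C)C)[C@H](O)[C@H]1OC(=O)/C(C)=C\C | target

**Step count and risks**

Total step count: 15. Longest linear sequence: 15 steps (from 1).

Three steps most likely to fail:

Step 8. The unactivated vinyl group is a weak π-nucleophile toward the SnCl4-bound aldehyde, so ionisation of the tertiary allylic silyl ether, chloride capture of the secondary cation or migration of the C1–C5 bond may compete with the desired addition and shift. The fallback sets out from aldehyde 16. Acetalisation with benzyloxytrimethylsilane and catalytic TMSOTf (CH2Cl2, −78 °C) should give the dibenzyl acetal F1. SnCl4 (CH2Cl2, −78 → −23 °C) ionises it to a free alkyl oxocarbenium ion, the initiator for which this Prins–pinacol annulation is established, and should give the cis-fused C2 benzyl ether F2. Hydrogenolysis (H2, Pd/C, EtOAc) then comes back to the route at 18.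

Step 2. Hydride transfer to the hindered β,β-disubstituted enone may be slow, the open transition state of the Lewis-acid aldol may give poor syn/anti selection, and the PMB ether may be lost to TiCl4. The fallback sets out from 4: the conjugate reduction is run alone and the enol silane 7 is isolated. MeLi (THF, 0 °C) releases the lithium enolate F3, and ClTi(OiPr)3 converts it into the tris(isopropoxy)titanium enolate F4. Addition of 6 at −78 °C then passes through a closed transition state, which for such titanium enolates of cyclic ketones favours the syn adduct, and comes back to the route at 8.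

Step 9. The cis/trans equilibrium may leave too much cis isomer, or E1cB loss of the C6 silyloxy group through the C4–C5 enolate may compete. The fallback uses kinetic instead of thermodynamic control and sets out from 18. TMSCl/NaI/Et3N (MeCN, rt) should give the more substituted C3a=C4 enol silane with the C2 hydroxyl also silylated, the bis(trimethylsilyl) compound F5. Protonation at carbon at −78 °C (HCl, THF) is expected to occur axially on the face anti to the C7a hydrogen and away from the silyloxy group at C1, and the same acidic work-up frees the C2 hydroxyl, coming back to the route at 19.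

**Further compounds**

F1 | step 8 | dibenzyl acetal of aldehyde 16 | C=C[C@]1(O[Si](CC)(CC)CC)[C@@H]([C@@H](O[Si](C)(C)C(C)(C)C)C(OCc2ccccc2)OCc2ccccc2)[C@H](C(C)C)[C@H](O[Si](C)(C)C(C)(C)C)C1
F2 | step 8 | cis-fused 2-benzyloxy-1,6-bis(TBS-oxy)-7-isopropyl-octahydro-4H-inden-4-one | O=C1[C@H]2C[C@@H](OCc3ccccc3)[C@H](O[Si](C)(C)C(C)(C)C)[C@H]2[C@H](C(C)C)[C@H](O[Si](C)(C)C(C)(C)C)C1
F3 | step 2 | lithium enolate of (4R)-cis-4-(TBS-oxy)-3-isopropylcyclopentanone | [Li]OC1=C[C@H](C(C)C)[C@H](O[Si](C)(C)C(C)(C)C)C1
F4 | step 2 | tris(isopropoxy)titanium enolate of (4R)-cis-4-(TBS-oxy)-3-isopropylcyclopentanone | CC(C)O[Ti](OC(C)C)(OC(C)C)OC1=C[C@H](C(C)C)[C@H](O[Si](C)(C)C(C)(C)C)C1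
F5 | step 9 | C3a=C4 trimethylsilyl enol ether of 18 with the C2 hydroxyl as trimethylsilyl ether | C[Si](C)(C)OC1=C2C[C@@H](O[Si](C)(C)C)[C@H](O[Si](C)(C)C(C)(C)C)[C@H]2[C@H](C(C)C)[C@H](O[Si](C)(C)C(C)(C)C)C1
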